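**Retrosynthetic overview**
1. 12 ⇐ 11, in which the ring C phenol is masked as an acetate. Compound 11 already holds all carbons, the C1=C2 double bond and both stereocentres. Locants are those of the 3,4-dihydronaphthalene-2-carboxylate name; ring A is the fused arene, ring B the carbocycle, ring C the pendant aryl.
2. Ring B of 11 is opened at C1–C8a and C4–C4a in one stroke. Ring A leaves as free 2,6-dimethoxyphenol 8. C1–C4 remain as the bicyclic hemiacetal 7, in which C1 (aldehyde level) is tied to the CH2OH oxygen (temporary oxolane) and C2 is tied to C4 (temporary cyclopropane).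
3. Enabling feature: ring A is a symmetric 2,6-dimethoxyphenol. Its carbon para to OH (future C8a) is the first nucleophile, and the two equivalent carbons ortho/para to the OMe groups (future C4a) are the second. Because C1 stands next to the strained C2–C4 bond, a cation at C1 turns into the C1=C2 double bond plus a benzylic cation at C4.
4. 7 ⇐ lactone 6 ⇐ formylcyclopropane 4 ⇐ O-acetylsinapaldehyde 2 + dimethyl bromomalonate 3. The organocatalytic cyclopropanation sets C3, the only stereocentre that has to be carried.
5. Ring order: cyclopropane (step 2), oxolane ring (step 3), ring B (step 5, which consumes both temporary rings).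

Key step: step 5

Remark: the sense of induction in step 2 follows the usual shielding model for the (S)-catalyst, and the (R)-catalyst would be used if the opposite sense were found; 7 is used as its hemiacetal epimer mixture because that carbon becomes planar in step 5.

Step 1
Reactants: 1 sinapaldehyde, (E)-3-(4-hydroxy-3,5-dimethoxyphenyl)prop-2-enal
Product: 2 4-[(E)-3-oxoprop-1-en-1-yl]-2,6-dimethoxyphenyl acetate
Conditions: Ac2O, pyridine, rt
Reagents that add atoms: acetic anhydride, CC(=O)OC(C)=O
Why: Phenol O-acylation, which turns the para oxygen of ring C from a donor into a weak acceptor, so that the enal becomes more electrophilic for step 2 and the benzylic carbon stays silent in step 5 until it is needed.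

Step 2
Reactants: 2 4-[(E)-3-oxoprop-1-en-1-yl]-2,6-dimethoxyphenyl acetate; 3 dimethyl bromomalonate
Product: 4 dimethyl (2S,3R)-2-(4-acetoxy-3,5-dimethoxyphenyl)-3-formylcyclopropane-1,1-dicarboxylate
Conditions: (S)-α,α-diphenylprolinol trimethylsilyl ether (20 mol %), 2,6-lutidine (1.1 equiv), CH2Cl2, 0 °C → rt
Reagents that add atoms: none
Why: Organocatalytic Michael-initiated ring closure (iminium then enamine), in which the bromomalonate anion adds to the face of the iminium ion left open by the diphenyl(silyloxy)methyl group and the enamine then displaces bromide (3-exo-tet), so that both ring stereocentres are set by the catalyst and their trans relation follows from the E-enal.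

Step 3
Reactants: 4 dimethyl (2S,3R)-2-(4-acetoxy-3,5-dimethoxyphenyl)-3-formylcyclopropane-1,1-dicarboxylate
Product: 6 methyl (1S,5R,6S)-6-(4-acetoxy-3,5-dimethoxyphenyl)-2-oxo-3-oxabicyclo[3.1.0]hexane-1-carboxylate, via hydroxy diester 5 (not isolated)
Conditions: NaBH4, THF–MeOH 9:1, −20 °C; AcOH quench; then PPTS (cat.), toluene, 40 °C
Reagents that add atoms: none
Why: Chemoselective borohydride reduction of the aldehyde followed by lactonisation, in which only the ester cis to the new CH2OH group can close the five-membered ring, so the two ester groups are told apart and the former malonate carbon becomes a defined stereocentre.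

Step 4
Reactants: 6 methyl (1S,5R,6S)-6-(4-acetoxy-3,5-dimethoxyphenyl)-2-oxo-3-oxabicyclo[3.1.0]hexane-1-carboxylate
Product: 7 methyl (1R,5R,6S)-6-(4-acetoxy-3,5-dimethoxyphenyl)-2-hydroxy-3-oxabicyclo[3.1.0]hexane-1-carboxylate (both C2 epimers)
Conditions: Sia2BH (2.5 equiv, from BH3·THF and 2-methylbut-2-ene), THF, 0 °C → rt; then H2O
Reagents that add atoms: none
Why: Semi-reduction of a γ-lactone with disiamylborane, which stops at the hemiacetal stage and leaves carboxylic esters alone (as in the reduction of acylated aldonolactones), the new hemiacetal centre being formed without control and without consequence.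

Step 5
Reactants: 7 methyl (1R,5R,6S)-6-(4-acetoxy-3,5-dimethoxyphenyl)-2-hydroxy-3-oxabicyclo[3.1.0]hexane-1-carboxylate; 8 2,6-dimethoxyphenol
Product: 11 methyl (3R,4S)-4-(4-acetoxy-3,5-dimethoxyphenyl)-6-hydroxy-3-(hydroxymethyl)-5,7-dimethoxy-3,4-dihydronaphthalene-2-carboxylate, via C-aryl oxabicycle 9 (not isolated), via homoallyl cation 10 (not isolated)
Conditions: Sc(OTf)3 (15 mol %), 4 Å MS, ClCH2CH2Cl, −20 °C, slow addition of 8, then 60 °C
Reagents that add atoms: none
Why: Proposed new method: Sc(OTf)3 ionises the hemiacetal of 7 to an oxocarbenium ion that is taken by the carbon para to OH of 8 (both ortho carbons carry OMe) to give 9, whose new benzylic C1–O bond, now pushed by that para OH, ionises in turn and releases the CH2OH group. The cyclopropylcarbinyl cation so formed has no hydrogen on C2 to lose, so it relieves its ring strain by breaking the C2–C4 bond, which creates the C1=C2 double bond (conjugated with ring A and the ester) and moves the charge to benzylic C4 (10). Ring B then closes by Friedel–Crafts attack on C4 of the ring A carbon next to the side chain, ortho to one and para to the other OMe group (six-membered cation–arene closure, 6-endo with respect to the arene π bond), and since the two candidate carbons are equivalent by symmetry only one constitution can result. The closest known reaction types are the acid-catalysed para-hydroxyalkylation (C-glycosylation type) of phenols by hemiacetals and the Lewis-acid ring expansion of aryl(2-arylcyclopropyl)carbinols to 1-aryl-1,2-dihydronaphthalenes; what is new is their merger into one intermolecular (4+2) annulation of a free phenol. C3 is carried over untouched from 7, and C4 is set in the closure of the planar cation under control of C3: in the half-chair the C4 aryl must stand pseudoaxial to avoid the C5 methoxy group and the C3 CH2OH pseudoaxial to avoid the C2 ester, which is possible only on opposite faces and should give the trans (3R,4S) product. The step needs 8 to meet C1 before C4 can ionise, which is secured by the acetate on ring C (no para donor, two meta OMe groups), by the single ester on the closed hemiacetal, by the cold start, and by the slow addition of 8, which also holds back a second arylation at C1.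

Step 6
Reactants: 11 methyl (3R,4S)-4-(4-acetoxy-3,5-dimethoxyphenyl)-6-hydroxy-3-(hydroxymethyl)-5,7-dimethoxy-3,4-dihydronaphthalene-2-carboxylate
Product: 12 methyl (3R,4S)-6-hydroxy-4-(4-hydroxy-3,5-dimethoxyphenyl)-3-(hydroxymethyl)-5,7-dimethoxy-3,4-dihydronaphthalene-2-carboxylate
Conditions: K2CO3 (20 mol %), degassed MeOH, Ar, 0 °C → rt; aq. NH4Cl
Reagents that add atoms: none
Why: Base-catalysed methanolysis (transesterification) of the aryl acetate, by far the best acyl donor present, while the conjugated methyl ester can only exchange OMe for OMe, no stereocentre carries an acidic hydrogen, and lactonisation is held back because the trans-diaxial half-chair keeps the CH2OH group away from the ester.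

**Compound list**
1 | sinapaldehyde, (E)-3-(4-hydroxy-3,5-dimethoxyphenyl)prop-2-enal | COc1cc(/C=C/C=O)cc(OC)c1O | starting material
2 | 4-[(E)-3-oxoprop-1-en-1-yl]-2,6-dimethoxyphenyl acetate | CC(=O)Oc1c(OC)cc(/C=C/C=O)cc1OC | intermediate
3 | dimethyl bromomalonate | COC(=O)C(Br)C(=O)OC | starting material
4 | dimethyl (2S,3R)-2-(4-acetoxy-3,5-dimethoxyphenyl)-3-formylcyclopropane-1,1-dicarboxylate | O=C[C@@H]1[C@@H](c2cc(OC)c(OC(C)=O)c(OC)c2)C1(C(=O)OC)C(=O)OC | intermediate
5 | dimethyl (2S,3R)-2-(4-acetoxy-3,5-dimethoxyphenyl)-3-(hydroxymethyl)cyclopropane-1,1-dicarboxylate (not isolated) | OC[C@@H]1[C@@H](c2cc(OC)c(OC(C)=O)c(OC)c2)C1(C(=O)OC)C(=O)OC | intermediate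
6 | methyl (1S,5R,6S)-6-(4-acetoxy-3,5-dimethoxyphenyl)-2-oxo-3-oxabicyclo[3.1.0]hexane-1-carboxylate | COC(=O)[C@@]12C(=O)OC[C@@H]1[C@H]2c1cc(OC)c(OC(C)=O)c(OC)c1 | intermediate
7 | methyl (1R,5R,6S)-6-(4-acetoxy-3,5-dimethoxyphenyl)-2-hydroxy-3-oxabicyclo[3.1.0]hexane-1-carboxylate, C2 epimers | COC(=O)[C@@]12C(O)OC[C@@H]1[C@H]2c1cc(OC)c(OC(C)=O)c(OC)c1 | intermediate
8 | 2,6-dimethoxyphenol | COc1cccc(OC)c1O | starting material
9 | methyl (1R,5R,6S)-6-(4-acetoxy-3,5-dimethoxyphenyl)-2-(4-hydroxy-3,5-dimethoxyphenyl)-3-oxabicyclo[3.1.0]hexane-1-carboxylate, C2 epimers (not isolated) | COC(=O)[C@@]12C(c3cc(OC)c(O)c(OC)c3)OC[C@@H]1[C@H]2c1cc(OC)c(OC(C)=O)c(OC)c1 | intermediate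
10 | (2R,3E)-1-(4-acetoxy-3,5-dimethoxyphenyl)-4-(4-hydroxy-3,5-dimethoxyphenyl)-2-(hydroxymethyl)-3-(methoxycarbonyl)but-3-en-1-ylium (not isolated) | COC(=O)/C(=C/c1cc(OC)c(O)c(OC)c1)[C@H](CO)[CH+]c1cc(OC)c(OC(C)=O)c(OC)c1 | intermediate
11 | methyl (3R,4S)-4-(4-acetoxy-3,5-dimethoxyphenyl)-6-hydroxy-3-(hydroxymethyl)-5,7-dimethoxy-3,4-dihydronaphthalene-2-carboxylate | COC(=O)C1=Cc2cc(OC)c(O)c(OC)c2[C@H](c2cc(OC)c(OC(C)=O)c(OC)c2)[C@H]1CO | intermediate
12 | methyl (3R,4S)-6-hydroxy-4-(4-hydroxy-3,5-dimethoxyphenyl)-3-(hydroxymethyl)-5,7-dimethoxy-3,4-dihydronaphthalene-2-carboxylate | COC(=O)C1=Cc2cc(OC)c(O)c(OC)c2[C@H](c2cc(OC)c(O)c(OC)c2)[C@H]1CO | target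

Total step count: 6. Longest linear sequence: 6.

**Steps most likely to fail**

Step 5 (labelled step).
- What may go wrong: the cyclopropane may heterolyse before the first arylation, so that the phenol is captured at the wrong terminus. The C1 cation may be arylated a second time. An alkene of the wrong geometry may form and must first revert by protonation. The reaction may stall at the ether stage because the acetylated ring C supports the C4 cation too weakly.
- Fallback (known chemistry, the two bonds made in separate operations with a switch of the ring C electronics in between):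
  - Starting from 7 and 8, only the phenol C-alkylation is run (Sc(OTf)3 cat., CH2Cl2, −20 °C), and 9 is isolated.
  - With no external arene left, the phenolic acetate is removed by neutral aminolysis (pyrrolidine, CH2Cl2, rt). This gives methyl (1R,5R,6S)-2,6-bis(4-hydroxy-3,5-dimethoxyphenyl)-3-oxabicyclo[3.1.0]hexane-1-carboxylate F1, in which ring C is now a strong donor.
  - Mild acid (CF3CO2H cat., CH2Cl2, 0 °C) then brings about the known ring expansion of an aryl cyclopropylcarbinyl ether to the 1-aryl-1,2-dihydronaphthalene.
  - The sequence comes back to the route at 12.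

Step 4.
- What may go wrong: hydride transfer may be sluggish to a carbonyl group flanked by a quaternary cyclopropane carbon, or the aryl acetate may be lost in competition.
- Fallback (reductive acetylation in place of isolating a hemiacetal):
  - Starting from 6, iBu2AlH (CH2Cl2, −78 °C) is followed in the same flask by pyridine, DMAP and Ac2O, which trap the aluminium hemiacetal and restore any aryl acetate that was cleaved.
  - This gives methyl (1R,5R,6S)-2-acetoxy-6-(4-acetoxy-3,5-dimethoxyphenyl)-3-oxabicyclo[3.1.0]hexane-1-carboxylate F2.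
  - F2 takes the place of 7 in step 5, ionises to the same oxocarbenium ion, and comes back to the route at 11.

Step 2.
- What may go wrong: catalyst turnover may be slow with an electron-rich enal, the amine catalyst may be N-acylated by the aryl acetate, or base may open the product cyclopropane and erode the optical purity.
- Fallback (intramolecular carbene route), starting from 2:
  - Luche reduction (NaBH4, CeCl3·7H2O, MeOH, 0 °C) gives 4-[(E)-3-hydroxyprop-1-en-1-yl]-2,6-dimethoxyphenyl acetate F3.
  - Acylation with methyl malonyl chloride (pyridine, CH2Cl2) gives (E)-3-(4-acetoxy-3,5-dimethoxyphenyl)allyl methyl malonate F4.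
  - Regitz diazo transfer (p-ABSA, Et3N, MeCN) gives (E)-3-(4-acetoxy-3,5-dimethoxyphenyl)allyl methyl 2-diazomalonate F5.
  - Enantioselective intramolecular cyclopropanation follows with the monovalent copper salt [Cu(MeCN)4]PF6 and a C2-symmetric tert-butyl bis(oxazoline). The ligand antipode is chosen for the (1S,5R,6S) series, with enrichment by recrystallisation if needed.
  - The E-alkene places the aryl group exo, and the sequence comes back to the route at 6.

**Further compounds**
F1 | step 5 | methyl (1R,5R,6S)-2,6-bis(4-hydroxy-3,5-dimethoxyphenyl)-3-oxabicyclo[3.1.0]hexane-1-carboxylate | COC(=O)[C@@]12C(c3cc(OC)c(O)c(OC)c3)OC[C@@H]1[C@H]2c1cc(OC)c(O)c(OC)c1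
F2 | step 4 | methyl (1R,5R,6S)-2-acetoxy-6-(4-acetoxy-3,5-dimethoxyphenyl)-3-oxabicyclo[3.1.0]hexane-1-carboxylate | COC(=O)[C@@]12C(OC(C)=O)OC[C@@H]1[C@H]2c1cc(OC)c(OC(C)=O)c(OC)c1
F3 | step 2 | 4-[(E)-3-hydroxyprop-1-en-1-yl]-2,6-dimethoxyphenyl acetate | CC(=O)Oc1c(OC)cc(/C=C/CO)cc1OC
F4 | step 2 | (E)-3-(4-acetoxy-3,5-dimethoxyphenyl)allyl methyl malonate | COC(=O)CC(=O)OC/C=C/c1cc(OC)c(OC(C)=O)c(OC)c1
F5 | step 2 | (E)-3-(4-acetoxy-3,5-dimethoxyphenyl)allyl methyl 2-diazomalonate | COC(=O)C(=[N+]=[N-])C(=O)OC/C=C/c1cc(OC)c(OC(C)=O)c(OC)c1
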